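Abbreviations used throughout: geranyl = (2E)-3,7-dimethylocta-2,6-dien-1-yl; MOM = methoxymethyl; allyl = prop-2-en-1-yl. Atoms of the heterocycle carry flavonoid numbers (O1, C2, C3, C4, C4a, C5–C8, C8a; ring B primed).

## The problem

Compound 19 is a 2,3-trans-dihydroflavonol. Benzene ring A and dihydropyranone ring C share the C4a–C8a bond, ring B (4-hydroxyphenyl) sits on C2, and a hydroxyl sits on C3. Ring A is pentasubstituted and its three oxygens all differ (O1 in ring C, OMe at C5, OH at C7). The geranyl chain at C6 lies between C5–OMe and C7–OH, so differentiating a phloroglucinol core is half of the task. C2 and C3 (both R) are adjacent. C3 is alpha to the C4 ketone and epimerisable, and at equilibrium it follows C2 into the diequatorial trans arrangement, so only C2 needs absolute control. C2 can be lost in two ways: expulsion of O1 from a C3 enolate (E1cB ring opening), or ionisation of C2–O1 driven by a free 4'-OH (para-quinone methide). In the second case C3 dictates C2, which would carry a 2,3-cis intermediate into the wrong enantiomeric series. The geranyl group rules out hydrogenolysis, osmylation and electrophilic oxidants; its E alkene must not be scrambled, and next to a free 7-OH it cyclises to a chroman in strong acid. The alpha-ketol is air-oxidised to the flavonol and contracts to a benzofuranone in hot base. The enabling feature is the C4 ketone/C3 carbinol pair of ring C. It is an alpha-ketol whose carbonyl carbon is bonded to ring A, which is the retron of a benzoin union between a ring A aldehyde (C4) and a carbonyl carbon C3 tethered through O1–C2.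

## Retrosynthesis

**19 from 18.** Only the two acetal O–CH2 bonds at O7 and O4' are cut.
- Both phenols must stay masked to the end. A free 7-OH beside geranyl invites chroman formation, and a free 4'-OH opens the quinone methide channel while C3 is still being adjusted.
- Silyl ethers would not outlast the carbonate-mediated alkylations. Benzyl ethers cannot be hydrogenolysed beside the geranyl alkenes. Allyl ethers would fall together with the allyl ester of 15, which is too early.
- 18 is no simpler in skeleton, but it separates the settling of C3 from phenol release.
- The forward step needs only short, cold methanolic acid, a treatment well precedented for geranylated phenol acetals.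

**18 from 15.** A carboxyl group is added retrosynthetically at C3; in the forward sense the C3–CO2 bond is cut.
- A formyl group at C3 as acceptor would lead to 18 directly, but it gives a dialdehyde with no built-in distinction between donor and acceptor.
- The ester turns C3 into a 1,2-dicarbonyl electrophile, acidifies C2–H (needed for racemisation) and leaves as CO2.
- Allyl is preferred to methyl. Halide-induced dealkylation in a hot dipolar solvent (Krapcho) would release an enediolate at temperatures where O1 expulsion and ring contraction are to be feared.
- Zerovalent palladium unlocks the allyl ester at room temperature. Acid 16 then loses CO2 to the neutral enediol 17.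
- The forward step must deliver trans C3 without touching C2.

**15 from 14.** The C3–C4 bond is cut.
- Ring C opens and both stereocentres disappear. 14 is a racemic, configurationally labile keto aldehyde made of two aromatic fragments joined by one ether bond.
- The neighbouring cuts (O1–C2, O1–C8a) keep an open chain that already holds both stereocentres. This cut instead creates C–C bond, ring and stereocentres together and needs no redox adjustment.
- The forward reaction must invert the polarity of the aldehyde only, close a six-membered ring, and select one of two rapidly interconverting C2 enantiomers.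

**14 from 6 and 13.** The O1–C2 ether bond is cut, giving salicylaldehyde 6 and the benzylic, alpha-keto-activated chloride 13, fragments of similar size.
- Forming O1–C8a instead would need an activated haloarene. Building the keto ester after ether formation would need carbanion chemistry beside a free aldehyde.
- The forward reaction must give O-alkylation of a chelated phenol under a base mild enough not to trigger aldol chemistry of the product.

**13 from 8 and 11 (through 12); 8 from 7; 11 from 9 and 10.** The C2–C3 bond is cut.
- A Darzens condensation of aldehyde 8 with dichloroacetate 11 gives chloroglycidate 12, which rearranges to 13 in the same flask.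
- An arylpyruvate route (esterification, phenol protection, bromination) is longer and generates hydrogen bromide beside an acetal.
- All precursors are simple. 8 comes from 7 by acetal protection, and 11 from 9 and 10 by esterification.

**6 from 5, 4, 3, and 3 from 1 and 2.** The C6–C1'' bond and three O–C bonds are cut.
- Geranylation comes first, on symmetric 1, where the two free ring positions are equivalent, so no regiochemical question arises.
- A Claisen–Cope relay from an O-geranyl ether is rejected. The Cope step passes through a quaternary linalyl-type centre and cannot guarantee the E alkene.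
- The oxygens of 3 are then told apart by their surroundings. O4 (para, unchelated) and O6 (unhindered) take the acetal to give 4. O2, wedged between geranyl and formyl, is left for methylation to give 5. The acetal ortho to the aldehyde is released selectively to give 6.

## Roads not taken

**Alternative 1:** ring A is built last.
- *Cut.* Four bonds of ring A are cut (C8–C8a, C5–C6, C7–C8, C4a–C5). This leads to the 6-diazoacetyl-2,3-dihydropyran-4-one A2, which already holds ring C with both stereocentres, and to the geranyl-substituted siloxyalkyne A3.
- *Key step.* Irradiation of A2 triggers a Wolff rearrangement to a vinylketene, which adds to A3 in a [2+2] sense. Heating opens the cyclobutenone (4π) and closes the dienylketene (6π) to phenol A1 (Danheiser benzannulation).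
- *Merit.* The mechanism dictates geranyl at C6, silyloxy at C7 and a free 5-OH ready for methylation. In this respect the road is clearly better than the chosen plan, whose ring A rests on steric and hydrogen-bond discrimination among phenols (steps 2 and 4).
- *Weak points.* The whole stereochemical burden moves to A2, for which no short entry is evident. Its C3–H is alpha to a ketone and its O1 is a vinylogous carboxylate leaving group, so the thermal phase threatens both centres. A3 contains a skipped enyne whose doubly activated CH2 isomerises easily under the basic conditions of ynolate chemistry. The behaviour of a ketene derived from a push–pull enone is uncertain. After A1 there remain methylation of a chelated phenol and removal of three different protecting groups.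
- *Comparison.* The chosen plan pays for its less elegant ring A with cheap, early steps, and it creates the stereocentres late and catalytically.

**Alternative 2:** ring C is closed at O1–C2.
- *Cut.* The precursor is the open-chain alpha,beta-dihydroxy ketone A5, defined only at the future C3.
- *Key step.* A mild Brønsted acid or a strongly hydrogen-bonding fluorinated alcohol ionises the benzylic hydroxyl to the para-quinone methide A6. The ortho phenol adds to it and gives A4.
- *Merits.* The closure is stereoconvergent at C2, since the trans product is the thermodynamic one. Only one stereocentre has to be made, by known asymmetric oxidation of a chalcone, and one acetal cleavage finishes the synthesis.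
- *Comparison.* This is probably the shorter and more predictable road, and the fallback to step 9 borrows from it.
- *Weak points for this target.* Dihydroxylation cannot tell the enone from the more electron-rich geranyl alkenes, so only nucleophilic epoxidation is usable. The stereocentre of A5 belongs to an open-chain alpha-ketol that can drift through its enediol before closure. A free 4'-OH, an acid and the geranyl chain must coexist in one flask. The absolute configuration at C2 is only relayed.
- *What the chosen plan sets against it.* C2 is set directly by a catalyst from racemic material, together with a C–C bond and the ring. No oxidant ever meets the geranyl chain. The 4'-OH stays masked until both centres are fixed. The two fragments are joined one step before the key step.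

**Alternative 3:** ring C is closed at O1–C8a.
- *Key step.* In fluoro ketone A8 the C2 alkoxide, generated with a strong silylamide base, displaces fluoride in an intramolecular SNAr reaction and gives A7.
- *Merits.* No bond to either stereocentre is broken, the position of closure is fixed by the fluorine, and the substitution is irreversible. In these respects it is as good as the chosen plan.
- *Weak points.* The ring that must accept the alkoxide carries two alkoxy donors and an alkyl group. It is activated only by a ketone that two ortho substituents twist out of conjugation. A beta-alkoxido ketone under strong base is set up for retro-aldol cleavage and C3 epimerisation, which would erase exactly the centres that were built beforehand. A geranylated fluororesorcinol building block has no short access. A7 bears an acetal at O5 where the target has a methyl ether, so the end game would have to methylate the least reactive, chelated 5-OH beside three other hydroxyls.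
- *Comparison.* The chosen plan also passes through a base-labile intermediate, but it turns that lability into the means of stereoconvergence.

Key step: step 9

Assumption: the sense of induction of the aminoindanol-derived carbene on this new substrate class cannot be deduced safely. The (5aS,10bR) salt is written, and its equally available mirror image is to be used if the closure favours 2S.

## Route

Step 1
Reactants: 1 2,4,6-trihydroxybenzaldehyde; 2 geranyl bromide
Product: 3 3-geranyl-2,4,6-trihydroxybenzaldehyde
Conditions: KOH (1.0 equiv), MeOH–H2O, 0 °C to rt; 2 (0.9 equiv)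
Reagents that add atoms: none
Why: C-alkylation of an ambident phloroglucinol phenoxide; the protic medium solvates oxygen and steers the soft allylic bromide to carbon, the two free ring positions of 1 are equivalent, and direct SN2 attack keeps the E alkene. A deficit of 2 limits dialkylation.

Step 2
Reactants: 3 3-geranyl-2,4,6-trihydroxybenzaldehyde
Product: 4 3-geranyl-2-hydroxy-4,6-bis(methoxymethoxy)benzaldehyde
Conditions: MOMCl (2.1 equiv), K2CO3, acetone, 0 °C to rt
Reagents that add atoms: chloromethyl methyl ether, COCCl
Why: Williamson-type acetalisation; the unchelated 4-OH reacts first, and of the two ortho hydroxyls the one at C6 is unhindered whereas that at C2 is wedged between geranyl and formyl and held in the stronger chelate. This is the pattern known from partial alkylation of 3-alkylated acylphloroglucinols.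

Step 3
Reactants: 4 3-geranyl-2-hydroxy-4,6-bis(methoxymethoxy)benzaldehyde
Product: 5 3-geranyl-2-methoxy-4,6-bis(methoxymethoxy)benzaldehyde
Conditions: MeI, K2CO3, DMF, 40 °C
Reagents that add atoms: iodomethane, CI
Why: Williamson methylation of the one remaining phenol; a dipolar aprotic solvent and the smallest electrophile overcome chelation and crowding, and no other acidic site is present.

Step 4
Reactants: 5 3-geranyl-2-methoxy-4,6-bis(methoxymethoxy)benzaldehyde
Product: 6 3-geranyl-6-hydroxy-2-methoxy-4-(methoxymethoxy)benzaldehyde
Conditions: HCl (0.1 M in MeOH), 0 °C, stopped at monocleavage; aq NaHCO3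
Reagents that add atoms: none
Why: Acid-catalysed transacetalisation; the aryl acetal ortho to a carbonyl group is cleaved faster because the carbonyl oxygen assists protonation and the released phenol is stabilised by chelation, a known selectivity of ortho-acyl aryl MOM ethers. The 4-O-MOM group survives and keeps the oxygen next to geranyl masked, so no chroman can form.

Step 5
Reactants: 7 4-hydroxybenzaldehyde
Product: 8 4-(methoxymethoxy)benzaldehyde
Conditions: MOMCl, K2CO3, acetone, rt
Reagents that add atoms: chloromethyl methyl ether, COCCl
Why: Routine Williamson-type protection of an acidic, unhindered phenol.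

Step 6
Reactants: 9 dichloroacetic acid; 10 allyl alcohol
Product: 11 allyl dichloroacetate
Conditions: TsOH·H2O (cat.), toluene, reflux, Dean–Stark
Reagents that add atoms: none
Why: Fischer esterification driven by azeotropic removal of water.

Step 7
Reactants: 8 4-(methoxymethoxy)benzaldehyde; 11 allyl dichloroacetate
Product: 13 allyl 3-chloro-3-[4-(methoxymethoxy)phenyl]-2-oxopropanoate (racemic), via allyl 2-chloro-3-arylglycidate 12 (not isolated)
Conditions: t-BuOK (1.0 equiv), THF, −78 to 0 °C, then rt; used crude
Reagents that add atoms: none
Why: Darzens condensation of a dichloroacetate; the aldolate displaces one chloride to give 12, whose benzylic C–O bond ionises readily next to the para-alkoxyphenyl ring, so the alkoxide collapses to the ketone and chloride returns at the benzylic carbon (known chloroglycidate to beta-chloro alpha-keto ester rearrangement). The bulky base avoids transesterification, and the racemate is what step 9 requires.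

Step 8
Reactants: 6 3-geranyl-6-hydroxy-2-methoxy-4-(methoxymethoxy)benzaldehyde; 13 allyl 3-chloro-3-[4-(methoxymethoxy)phenyl]-2-oxopropanoate
Product: 14 allyl 3-[2-formyl-4-geranyl-3-methoxy-5-(methoxymethoxy)phenoxy]-3-[4-(methoxymethoxy)phenyl]-2-oxopropanoate (racemic, C2 labile)
Conditions: K2CO3 (1.1 equiv), MeCN, 0 °C to rt; pH 5 buffer work-up
Reagents that add atoms: none
Why: Williamson ether synthesis with an alpha-halo ketone; the chloride is doubly activated (benzylic and alpha to a ketone), a dipolar aprotic solvent favours O- over C-alkylation of the phenoxide, and any residual 12 is opened at the same carbon and converges on 14. Low temperature and a mildly acidic work-up limit the time 14 spends as its enolate.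

Step 9
Reactants: 14 allyl 3-[2-formyl-4-geranyl-3-methoxy-5-(methoxymethoxy)phenoxy]-3-[4-(methoxymethoxy)phenyl]-2-oxopropanoate
Product: 15 allyl (2R,3S)-6-geranyl-3-hydroxy-5-methoxy-7-(methoxymethoxy)-2-[4-(methoxymethoxy)phenyl]-4-oxochromane-3-carboxylate (ester trans to ring B)
Conditions: (5aS,10bR)-2-(pentafluorophenyl)-5a,10b-dihydro-4H,6H-indeno[2,1-b][1,2,4]triazolo[4,3-d][1,4]oxazin-2-ium tetrafluoroborate (15 mol %), iPr2NEt (30 mol %), toluene (0.02 M), 4 Å MS, Ar, rt
Reagents that add atoms: none
Why: Proposed new method: base frees the carbene from the triazolium salt, it attacks the formyl carbon of 14, a 1,2-proton shift turns the adduct into the Breslow enaminol in which C4 is nucleophilic, C4 adds to the ester-activated ketone carbon C3, and collapse of the adduct expels the carbene and leaves the C4 ketone, so the C3–C4 bond forms with no change in overall oxidation level. The closest known reaction types are the enantioselective intramolecular crossed aldehyde–ketone benzoin of salicylaldehyde-derived keto ethers to 3-hydroxychroman-4-ones and the intermolecular dynamic kinetic cross-benzoin of racemic beta-halo alpha-keto esters; what has not been shown is their union, a ring closure that dynamically resolves a beta-aryloxy alpha-keto ester. Ring C closes in the 6-exo-trig mode (C4 attacks the C3 carbonyl, whose oxygen stays outside the new ring). C2 is controlled by the catalyst: the amine interconverts the enantiomers of 14 by enolisation faster than either cyclises (Curtin–Hammett situation), the chiral carbene is expected to close the 2R form faster through a chair-like transition state with ring B equatorial, and once C3 is quaternary C2–H is no longer alpha to a carbonyl group, so the centre is locked. C3 is controlled by C2 in the same transition state (larger ester equatorial and trans to ring B, developing alkoxide axial and hydrogen-bonded to the enaminol OH), and its sense is of no consequence because step 10 erases it. Which carbonyl donates and which accepts is fixed by the substrate, since a carbene can invert the polarity of the formyl group only; ester, acetals and alkenes are spectators, and dilution together with the two ortho substituents suppresses intermolecular benzoin. The selectivity most in need is closure against 5-exo aldol addition of the C2 enolate to the aldehyde: the weak amine, the acidic N-pentafluorophenyl salt and the low electrophilicity of a trialkoxy-substituted aldehyde should keep that aldol reversible, whereas the benzoin adduct is a sink.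

Step 10
Reactants: 15 allyl (2R,3S)-6-geranyl-3-hydroxy-5-methoxy-7-(methoxymethoxy)-2-[4-(methoxymethoxy)phenyl]-4-oxochromane-3-carboxylate
Product: 18 (2R,3R)-6-geranyl-3-hydroxy-5-methoxy-7-(methoxymethoxy)-2-[4-(methoxymethoxy)phenyl]chroman-4-one, via beta-keto acid 16 (not isolated), via 2H-chromene-3,4-diol 17 (not isolated)
Conditions: Pd(PPh3)4 (5 mol %), morpholine (3 equiv), degassed THF, rt; then Et3N (0.5 equiv), rt, until the 2,3-cis epimer has gone
Reagents that add atoms: none
Why: Tsuji-type deallylation–decarboxylation; zerovalent palladium ionises the allyl ester, morpholine takes up the allyl unit, acid 16 loses CO2 at room temperature through a cyclic transition state, and enediol 17 ketonises to the ring A-conjugated ketone. C3 is set under thermodynamic control by C2, since amine-mediated enolisation funnels the epimers into the diequatorial 2,3-trans form. C2 is spared because there is neither heat nor strong base and the 4'-oxygen is still masked; exclusion of air protects 17 from oxidation.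

Step 11
Reactants: 18 (2R,3R)-6-geranyl-3-hydroxy-5-methoxy-7-(methoxymethoxy)-2-[4-(methoxymethoxy)phenyl]chroman-4-one
Product: 19 (2R,3R)-6-geranyl-3,7-dihydroxy-2-(4-hydroxyphenyl)-5-methoxychroman-4-one (CNP0177937.1)
Conditions: HCl (1.25 M in MeOH), 0 °C to rt; aq NaHCO3
Reagents that add atoms: none
Why: Acid-catalysed transacetalisation of aryl MOM ethers, well precedented on prenylated and geranylated flavonoids; aryl acetals are cleaved much faster than a trisubstituted alkene is protonated, so a short, cool exposure should spare the geranyl chain and both stereocentres.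

## Compound list

1 | 2,4,6-trihydroxybenzaldehyde | O=Cc1c(O)cc(O)cc1O | starting material
2 | geranyl bromide | CC(C)=CCC/C(C)=C/CBr | starting material
3 | 3-geranyl-2,4,6-trihydroxybenzaldehyde | O=Cc1c(O)cc(O)c(C/C=C(\C)CCC=C(C)C)c1O | intermediate
4 | 3-geranyl-2-hydroxy-4,6-bis(methoxymethoxy)benzaldehyde | O=Cc1c(OCOC)cc(OCOC)c(C/C=C(\C)CCC=C(C)C)c1O | intermediate
5 | 3-geranyl-2-methoxy-4,6-bis(methoxymethoxy)benzaldehyde | O=Cc1c(OCOC)cc(OCOC)c(C/C=C(\C)CCC=C(C)C)c1OC | intermediate
6 | 3-geranyl-6-hydroxy-2-methoxy-4-(methoxymethoxy)benzaldehyde | O=Cc1c(O)cc(OCOC)c(C/C=C(\C)CCC=C(C)C)c1OC | intermediate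
7 | 4-hydroxybenzaldehyde | O=Cc1ccc(O)cc1 | starting material
8 | 4-(methoxymethoxy)benzaldehyde | O=Cc1ccc(OCOC)cc1 | intermediate
9 | dichloroacetic acid | OC(=O)C(Cl)Cl | starting material
10 | allyl alcohol | OCC=C | starting material
11 | allyl dichloroacetate | C=CCOC(=O)C(Cl)Cl | intermediate
12 | allyl 2-chloro-3-[4-(methoxymethoxy)phenyl]oxirane-2-carboxylate (racemic, not isolated) | C=CCOC(=O)C1(Cl)OC1c1ccc(OCOC)cc1 | intermediate
13 | allyl 3-chloro-3-[4-(methoxymethoxy)phenyl]-2-oxopropanoate (racemic) | C=CCOC(=O)C(=O)C(Cl)c1ccc(OCOC)cc1 | intermediate
14 | allyl 3-[2-formyl-4-geranyl-3-methoxy-5-(methoxymethoxy)phenoxy]-3-[4-(methoxymethoxy)phenyl]-2-oxopropanoate (racemic) | COc1c(C/C=C(\C)CCC=C(C)C)c(OCOC)cc(OC(C(=O)C(=O)OCC=C)c2ccc(OCOC)cc2)c1C=O | intermediate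
15 | allyl (2R,3S)-6-geranyl-3-hydroxy-5-methoxy-7-(methoxymethoxy)-2-[4-(methoxymethoxy)phenyl]-4-oxochromane-3-carboxylate | COc1c(C/C=C(\C)CCC=C(C)C)c(OCOC)cc2c1C(=O)[C@](O)(C(=O)OCC=C)[C@@H](c1ccc(OCOC)cc1)O2 | intermediate
16 | (2R,3S)-6-geranyl-3-hydroxy-5-methoxy-7-(methoxymethoxy)-2-[4-(methoxymethoxy)phenyl]-4-oxochromane-3-carboxylic acid (not isolated) | COc1c(C/C=C(\C)CCC=C(C)C)c(OCOC)cc2c1C(=O)[C@](O)(C(=O)O)[C@@H](c1ccc(OCOC)cc1)O2 | intermediate
17 | (2R)-6-geranyl-5-methoxy-7-(methoxymethoxy)-2-[4-(methoxymethoxy)phenyl]-2H-chromene-3,4-diol (not isolated) | COc1c(C/C=C(\C)CCC=C(C)C)c(OCOC)cc2c1C(O)=C(O)[C@@H](c1ccc(OCOC)cc1)O2 | intermediate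
18 | (2R,3R)-6-geranyl-3-hydroxy-5-methoxy-7-(methoxymethoxy)-2-[4-(methoxymethoxy)phenyl]chroman-4-one | COc1c(C/C=C(\C)CCC=C(C)C)c(OCOC)cc2c1C(=O)[C@H](O)[C@@H](c1ccc(OCOC)cc1)O2 | intermediate
19 | (2R,3R)-6-geranyl-3,7-dihydroxy-2-(4-hydroxyphenyl)-5-methoxychroman-4-one | COc1c(C/C=C(\C)CCC=C(C)C)c(O)cc2c1C(=O)[C@H](O)[C@@H](c1ccc(O)cc1)O2 | target

## Step count and least certain steps

Total: 11 steps. Longest linear sequence: 8 steps (1, 2, 3, 4, 8, 9, 10, 11) from 1.

**Step 9 (key step).**
- *Risk.* The most likely failure is slow formation of the Breslow intermediate, because the aldehyde is flanked by two alkoxy groups and deactivated by three donors. The C2 enolate would then have time for 5-exo aldol addition followed by irreversible oxalyl transfer. The second risk is insufficient discrimination between the interconverting enantiomers of 14.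
- *Fallback.* It uses known chemistry, sets out from 5 and comes back at 19. It gives up the C3–C4 closure for an O1–C2 closure.
 1. MeMgBr adds to 5 to give the 1-arylethanol F1.
 2. Dess–Martin periodinane oxidises it to the acetophenone F2.
 3. Claisen–Schmidt condensation with 8 (KOH, EtOH) gives the E-chalcone F3.
 4. Juliá–Colonna epoxidation (poly-L-leucine, urea–H2O2, DBU, THF) gives the (alphaR,betaS)-epoxychalcone F4. The nucleophilic peroxide attacks only the enone and leaves the geranyl alkenes alone.
 5. Methanolic HCl removes the three acetals. The phenol ortho to the ketone opens the epoxide at the benzylic carbon with inversion, which leads to 19.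

**Step 8.**
- *Risk.* The carbonate also deprotonates C2–H of freshly formed 14. The enolate can add to the neighbouring aldehyde, which is the first stage of a Rap–Stoermer benzofuran synthesis. In addition, 13 may be consumed by C-alkylation of the electron-rich phenoxide or by self-condensation.
- *Fallback.* It sets out from 13 and 6 and comes back at 14. The ether is made one oxidation level lower, where C2–H is not acidic.
 1. NaBH4 (MeOH, −78 °C) reduces 13 to the chlorohydrin F5.
 2. K2CO3 closes it to the aryl glycidate F6.
 3. The phenoxide of 6 opens F6 at the benzylic carbon (K2CO3, DMF, 50 °C), giving the alpha-hydroxy ester ether F7.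
 4. Dess–Martin periodinane oxidises F7 to 14 under non-basic conditions directly before step 9.

**Step 10.**
- *Risk.* Kinetic protonation of 17 from the face away from ring B would favour the 2,3-cis epimer. The amine equilibration might then be too slow, or might cost C2 through enolate-driven expulsion of O1.
- *Fallback.* It sets out from the crude product of step 10 (from 15) and comes back at 18. It corrects C3 by substitution instead of enolisation.
 1. The equilibration is omitted and the (2R,3S)-cis ketol F8 is separated.
 2. Mitsunobu inversion (PPh3, DIAD, 4-nitrobenzoic acid, toluene, 0 °C) gives the trans 4-nitrobenzoate F9.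
 3. The activated ester is removed by brief methanolysis (catalytic K2CO3, MeOH, 0 °C) to give 18.

**Step 2.**
- *Risk.* Incomplete discrimination between the two ortho hydroxyls would place an acetal on O2. After methylation this would feed the isomeric ring A pattern, the 8-geranyl series.
- *Fallback.* It sets out from 1 and 2 and comes back at 5. Regiochemistry is fixed by halogenation.
 1. 1 is converted with MOMCl and K2CO3 into 2-hydroxy-4,6-bis(methoxymethoxy)benzaldehyde F10, which raises no regiochemical question.
 2. NIS in DMF iodinates ortho to the free phenol, the less crowded and more activated site, giving the 3-iodo phenol F11.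
 3. MeI and K2CO3 give the 3-iodo-2-methoxy aldehyde F12.
 4. Stille coupling (Pd(PPh3)4, DMF, 90 °C) with tributyl(geranyl)stannane F13, made from 2 and Bu3SnLi, delivers 5.

**Step 11.**
- *Risk.* Acid-promoted addition of the liberated 7-OH (or of methanol) to the proximal geranyl alkene, and acid-induced ionisation at C2 once the 4'-OH is free.
- *Fallback.* It sets out from 18 and comes back at 19. The acetals are exchanged for silyl ethers under buffered aprotic conditions, so that no Brønsted acid meets the phenol/geranyl pair.
 1. TMSOTf and 2,2'-bipyridyl (MeCN, 0 °C to rt) convert 18 into the 3,7,4'-tris(trimethylsilyl) ether F14.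
 2. Water at neutral pH hydrolyses F14 to 19.

## Further compounds

F1 | step 9 | 1-[3-geranyl-2-methoxy-4,6-bis(methoxymethoxy)phenyl]ethanol (racemic) | COCOc1cc(OCOC)c(C/C=C(\C)CCC=C(C)C)c(OC)c1C(C)O
F2 | step 9 | 1-[3-geranyl-2-methoxy-4,6-bis(methoxymethoxy)phenyl]ethanone | COCOc1cc(OCOC)c(C/C=C(\C)CCC=C(C)C)c(OC)c1C(C)=O
F3 | step 9 | (E)-1-[3-geranyl-2-methoxy-4,6-bis(methoxymethoxy)phenyl]-3-[4-(methoxymethoxy)phenyl]prop-2-en-1-one | COCOc1cc(OCOC)c(C/C=C(\C)CCC=C(C)C)c(OC)c1C(=O)/C=C/c1ccc(OCOC)cc1
F4 | step 9 | [3-geranyl-2-methoxy-4,6-bis(methoxymethoxy)phenyl]{(2R,3S)-3-[4-(methoxymethoxy)phenyl]oxiran-2-yl}methanone | COCOc1cc(OCOC)c(C/C=C(\C)CCC=C(C)C)c(OC)c1C(=O)[C@@H]1O[C@H]1c1ccc(OCOC)cc1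
F5 | step 8 | allyl 3-chloro-2-hydroxy-3-[4-(methoxymethoxy)phenyl]propanoate (racemic, diastereomer mixture) | C=CCOC(=O)C(O)C(Cl)c1ccc(OCOC)cc1
F6 | step 8 | allyl 3-[4-(methoxymethoxy)phenyl]oxirane-2-carboxylate (racemic) | C=CCOC(=O)C1OC1c1ccc(OCOC)cc1
F7 | step 8 | allyl 3-[2-formyl-4-geranyl-3-methoxy-5-(methoxymethoxy)phenoxy]-2-hydroxy-3-[4-(methoxymethoxy)phenyl]propanoate (racemic, diastereomer mixture) | COc1c(C/C=C(\C)CCC=C(C)C)c(OCOC)cc(OC(C(O)C(=O)OCC=C)c2ccc(OCOC)cc2)c1C=O
F8 | step 10 | (2R,3S)-6-geranyl-3-hydroxy-5-methoxy-7-(methoxymethoxy)-2-[4-(methoxymethoxy)phenyl]chroman-4-one (2,3-cis) | COc1c(C/C=C(\C)CCC=C(C)C)c(OCOC)cc2c1C(=O)[C@@H](O)[C@@H](c1ccc(OCOC)cc1)O2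
F9 | step 10 | (2R,3R)-6-geranyl-5-methoxy-7-(methoxymethoxy)-2-[4-(methoxymethoxy)phenyl]-4-oxochroman-3-yl 4-nitrobenzoate | COc1c(C/C=C(\C)CCC=C(C)C)c(OCOC)cc2c1C(=O)[C@H](OC(=O)c1ccc(cc1)[N+](=O)[O-])[C@@H](c1ccc(OCOC)cc1)O2
F10 | step 2 | 2-hydroxy-4,6-bis(methoxymethoxy)benzaldehyde | O=Cc1c(O)cc(OCOC)cc1OCOC
F11 | step 2 | 2-hydroxy-3-iodo-4,6-bis(methoxymethoxy)benzaldehyde | O=Cc1c(O)c(I)c(OCOC)cc1OCOC
F12 | step 2 | 3-iodo-2-methoxy-4,6-bis(methoxymethoxy)benzaldehyde | O=Cc1c(OC)c(I)c(OCOC)cc1OCOC
F13 | step 2 | tributyl[(2E)-3,7-dimethylocta-2,6-dien-1-yl]stannane | CCCC[Sn](CCCC)(CCCC)C/C=C(\C)CCC=C(C)C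
F14 | step 11 | (2R,3R)-6-geranyl-5-methoxy-3,7-bis(trimethylsilyloxy)-2-[4-(trimethylsilyloxy)phenyl]chroman-4-one | COc1c(C/C=C(\C)CCC=C(C)C)c(O[Si](C)(C)C)cc2c1C(=O)[C@H](O[Si](C)(C)C)[C@@H](c1ccc(O[Si](C)(C)C)cc1)O2
A1 | alternative 1 | (2R,3R)-3-(tert-butyldimethylsilyloxy)-6-geranyl-5-hydroxy-4'-(methoxymethoxy)-7-(triisopropylsilyloxy)flavanone | Oc1c(C/C=C(\C)CCC=C(C)C)c(O[Si](C(C)C)(C(C)C)C(C)C)cc2c1C(=O)[C@H](O[Si](C)(C)C(C)(C)C)[C@@H](c1ccc(OCOC)cc1)O2
A2 | alternative 1 | (2R,3R)-3-(tert-butyldimethylsilyloxy)-6-(diazoacetyl)-2-[4-(methoxymethoxy)phenyl]-2,3-dihydropyran-4-one | [N-]=[N+]=CC(=O)C1=CC(=O)[C@H](O[Si](C)(C)C(C)(C)C)[C@@H](c2ccc(OCOC)cc2)O1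
A3 | alternative 1 | (E)-5,9-dimethyl-1-(triisopropylsilyloxy)deca-4,8-dien-1-yne | CC(C)=CCC/C(C)=C/CC#CO[Si](C(C)C)(C(C)C)C(C)C
A4 | alternative 2 | (2R,3R)-6-geranyl-3,4'-dihydroxy-5-methoxy-7-(methoxymethoxy)flavanone | COc1c(C/C=C(\C)CCC=C(C)C)c(OCOC)cc2c1C(=O)[C@H](O)[C@@H](c1ccc(O)cc1)O2
A5 | alternative 2 | (2R)-1-[3-geranyl-6-hydroxy-2-methoxy-4-(methoxymethoxy)phenyl]-2,3-dihydroxy-3-(4-hydroxyphenyl)propan-1-one (either configuration at C3) | COc1c(C/C=C(\C)CCC=C(C)C)c(OCOC)cc(O)c1C(=O)[C@H](O)C(O)c1ccc(O)cc1
A6 | alternative 2 | 4-{(2R)-3-[3-geranyl-6-hydroxy-2-methoxy-4-(methoxymethoxy)phenyl]-2-hydroxy-3-oxopropylidene}cyclohexa-2,5-dien-1-one | COc1c(C/C=C(\C)CCC=C(C)C)c(OCOC)cc(O)c1C(=O)[C@H](O)C=C1C=CC(=O)C=C1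
A7 | alternative 3 | (2R,3R)-6-geranyl-3,5,7,4'-tetrakis(methoxymethoxy)flavanone | COCOc1c(C/C=C(\C)CCC=C(C)C)c(OCOC)cc2c1C(=O)[C@H](OCOC)[C@@H](c1ccc(OCOC)cc1)O2
A8 | alternative 3 | (2R,3R)-1-[6-fluoro-3-geranyl-2,4-bis(methoxymethoxy)phenyl]-3-hydroxy-2-(methoxymethoxy)-3-[4-(methoxymethoxy)phenyl]propan-1-one | COCOc1c(C/C=C(\C)CCC=C(C)C)c(OCOC)cc(F)c1C(=O)[C@H](OCOC)[C@@H](c1ccc(OCOC)cc1)O
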